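- Nearly all of the L is left over at the last cedar reading, if one L goes into each X, so the cedar run shows the pace of L while cL has barely moved.

common to all: D 0.80 M
- cedar: L 1.3 M; E 0.040 M; run made earlier
- flask: L 0.640 M; E 0.0400 M; time 8.0 min

cedar run (percent of the D charged): time / s: X / % = 10.0: 0.4; 25.0: 1.9; 40.0: 3.7; 60.0: 6.9; 90.0: 12.6

(readings scatter by 0.3 percentage points)

- solid, in amounts per volume of the solution: D
- at the start none of D is in solution

- winter: doubling the dissolution coefficient of D, all else as stated
- dawn: doubling the amount of L, all else as stated
- autumn: doubling the solubility of D, all else as stated

- amount of X at 8.0 min, in percent of the D charged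
- the change that raises the amount of X at 8.0 min, in percent of the D charged most ("none" if none brings more than 2 percentage points) (winter / dawn / autumn / none)
- amount of X at 8.0 min, in percent of the D charged, after autumn

- The flask looks nearly like cedar: both hold D at 0.80 M and E at 0.0400 M, but the flask has cL 0.640 M, about half of cedar's 1.3 M. I assume that the same charges of D and E give each L molecule the same odds in both.
- Between the last two cedar readings, X rises 5.7 percentage points in 30.0 s. Per L present, that reads as a pseudo-first-order constant of 0.0702 min⁻¹, with each reading scattered by 0.3 points.
- So I follow one molecule of L: its chance of having become X by 8.0 min is 42.9%. This L chance, the share of an L charge turned into X by that time, does not depend on cL in my reckoning.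
- In my reckoning the two flasks end apart because cedar holds more L than this flask, and the same chance acts on each charge. The chance gives 69.8% of the D on cedar's charge, but 34.4% here.
- Doubling L doubles my figure to 68.8%, so I choose dawn; the cedar readings give me no figure for autumn.
- The forecast gives 45% (range 33% to 68%), 66% after autumn and dawn as the best change, and it says: “The data do not separate dissolution from reaction control”.
- The flask gives 36.4%, with dawn the best change at a gain of 25 points, and 38.8% after autumn.

    D + E → J (k = 2.09 M⁻¹ min⁻¹)
    2 Q → G (k = 0.110 M⁻¹ min⁻¹)
    Q + L → X (k = 0.227 M⁻¹ min⁻¹)
    D ⇌ Q, rate k4*(cs4 - [Q]) while solid is left; crystals form when [Q] > cs4 (solubility = 0.420 M, k = 1.66 min⁻¹)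

- At 8.00 min, this flask has 55% of its L left.
- The flask with 0.16 M of L tests the chance again: it gives 8.58% of the D, and that flask holds 9.71% of X at 8.00 min.

(The data were computed for an exercise; the scatter is artificial.)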